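**Retrosynthetic overview**

- Enabling feature: in the 2,3,4,7-tetrahydrooxepine ring the ether oxygen O1 is allylic (O1–C7H2–C6=C5), and its other neighbour, the fully substituted C2, is α to the carboxyl and β to the aryl ketone. C2 can therefore be taken back to the ketone oxidation level, as the ketal carbon of an α-keto ester.
- Key disconnections: O1–C2 (acid-catalysed addition of a 2-substituted allylic alcohol to a 2-methoxyacrylate) and C5=C6 (ring-closing metathesis), both in one flask, giving a cyclic methyl ketal. The methoxy group is a temporary activating group.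
- C2–CH2C(=O)Ar: enantioselective Mukaiyama-type addition of the aryl ketone enol silane to the cyclic oxocarbenium ion expels the methoxy group and sets the only stereocentre (R).
- Fragments: dimethyl oxalate plus butenyl Grignard; 5-bromo-2-methylpent-2-ene (allylic oxidation fixes the E-alkene) plus 2-bromoallyl alcohol; 2',5'-dihydroxyacetophenone.
- Ring order: the arene is bought and stays aromatic; the oxepene is the only ring made (step 8); ester cleavage and desilylation finish the route.

Key step: step 8

Remark: ring positions follow the oxepine numbering of the target (O1, C2 quaternary, C3, C4, C5=C6, C7), the required configuration at C2 is R, and the butenyl Grignard reagent is taken as its commercial THF solution.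

**Route**

Step 1
Reactants: 1 dimethyl oxalate; 2 but-3-en-1-ylmagnesium bromide
Product: 3 methyl 2-oxohex-5-enoate
Conditions: 2 added slowly to 1 (2 equiv), THF, −78 °C; 1 N HCl quench
Reagents that add atoms: none
Why: Inverse Grignard addition to excess dialkyl oxalate at low temperature should stop at the α-keto ester, because the magnesium hemiketal survives until the acidic quench (Grignard acylation).

Step 2
Reactants: 3 methyl 2-oxohex-5-enoate
Product: 4 methyl 2,2-dimethoxyhex-5-enoate
Conditions: HC(OMe)3 (3 equiv), MeOH, H2SO4 (cat.), 60 °C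
Reagents that add atoms: trimethyl orthoformate, COC(OC)OC
Why: Acid-catalysed ketalisation of the electrophilic keto group with orthoformate as dehydrating methanol donor is standard for pyruvate-type esters and leaves the ester and terminal alkene untouched.

Step 3
Reactants: 4 methyl 2,2-dimethoxyhex-5-enoate
Product: 5 methyl 2-methoxyhexa-2,5-dienoate (mixture of C2=C3 isomers)
Conditions: TMSOTf (1.2 equiv), i-Pr2NEt (1.5 equiv), CH2Cl2, 0 °C to rt
Reagents that add atoms: none
Why: The silyl triflate ionises one methoxy group and the hindered amine removes the only adjacent proton (C3–H), a ketal-to-enol-ether elimination that should give the captodative 2-methoxyacrylate without moving the terminal alkene.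

Step 4
Reactants: 6 5-bromo-2-methylpent-2-ene
Product: 7 (E)-5-bromo-2-methylpent-2-en-1-ol
Conditions: SeO2 (cat.), t-BuOOH, salicylic acid (cat.), CH2Cl2, rt
Reagents that add atoms: tert-butyl hydroperoxide, CC(C)(C)OO (oxygen relayed by catalytic SeO2, O=[Se]=O)
Why: Riley allylic oxidation (ene reaction, then [2,3]-sigmatropic shift) hydroxylates the methyl group trans to the chain of a trisubstituted alkene, which fixes the E geometry of the side chain.

Step 5
Reactants: 7 (E)-5-bromo-2-methylpent-2-en-1-ol
Product: 8 {[(E)-5-bromo-2-methylpent-2-en-1-yl]oxy}(tert-butyl)dimethylsilane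
Conditions: TBSCl, imidazole, CH2Cl2, 0 °C to rt
Reagents that add atoms: tert-butyldimethylsilyl chloride, CC(C)(C)[Si](C)(C)Cl
Why: Standard silylation of a primary allylic alcohol; the same silyl group is used on all three hydroxyls so that they fall together in the last step.

Step 6
Reactants: 8 {[(E)-5-bromo-2-methylpent-2-en-1-yl]oxy}(tert-butyl)dimethylsilane; 9 2-bromoprop-2-en-1-ol
Product: 11 (E)-7-[(tert-butyldimethylsilyl)oxy]-6-methyl-2-methylidenehept-5-en-1-ol, via alkylzinc bromide 10 (not isolated)
Conditions: Zn dust, LiCl, THF, 50 °C; then 9, Pd(OAc)2 (2 mol%), SPhos (4 mol%), THF, 25 °C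
Reagents that add atoms: none
Why: LiCl-assisted zinc insertion gives a primary alkylzinc that tolerates the silyl ether, and Negishi sp3–sp2 coupling with the vinyl bromide should install the 1,1-disubstituted alkene regiospecifically, the weakly basic organozinc tolerating the free hydroxyl.

Step 7
Reactants: 12 1-(2,5-dihydroxyphenyl)ethan-1-one
Product: 13 tert-butyl({1-[2,5-bis(tert-butyldimethylsilyloxy)phenyl]ethenyl}oxy)dimethylsilane
Conditions: TBSOTf (3.5 equiv), Et3N (5 equiv), CH2Cl2, 0 °C to rt
Reagents that add atoms: tert-butyldimethylsilyl trifluoromethanesulfonate, CC(C)(C)[Si](C)(C)OS(=O)(=O)C(F)(F)F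
Why: Silyl triflate and amine silylate both phenols and soft-enolise the methyl ketone (one enolisable position only), giving the Mukaiyama donor in one operation.

Step 8
Reactants: 5 methyl 2-methoxyhexa-2,5-dienoate; 11 (E)-7-[(tert-butyldimethylsilyl)oxy]-6-methyl-2-methylidenehept-5-en-1-ol
Product: 15 methyl 6-{(E)-5-[(tert-butyldimethylsilyl)oxy]-4-methylpent-3-en-1-yl}-2-methoxy-2,3,4,7-tetrahydrooxepine-2-carboxylate (racemic), via mixed ketal 14 (not isolated)
Conditions: 5 (1.5 equiv), camphorsulfonic acid (2 mol%), CH2Cl2, 0 °C; Et3N (5 mol%), evaporate; second-generation Hoveyda–Grubbs catalyst (5 mol%), CH2Cl2 (0.005 M), 40 °C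
Reagents that add atoms: none
Why: The acid protonates the captodative enol ether 5 at C3 and the ester-substituted oxocarbenium ion is captured by the primary allylic alcohol 11 in Markovnikov fashion, joining the two fragments at the fully substituted carbon as mixed ketal 14 (the O1–C2 bond); after neutralisation the Ru alkylidene loads on the monosubstituted butenyl alkene and closes onto the 1,1-disubstituted allyl ether with loss of ethylene (the C5=C6 bond). The closest known reaction types are mixed-ketal formation from alcohols and 2-alkoxyalkenes (as in 2-methoxypropene protection) and ring-closing metathesis of alkenyl allyl ethers and ketals to 2,3,4,7-tetrahydrooxepines. The oxepene, the only ring formed, is closed by RCM as a seven-membered ring whose trisubstituted alkene is necessarily ring-cis, with the gem-disubstituted ketal carbon favouring cyclisation. The new stereocentre (ketal C2) is formed without control and deliberately as a racemate, because step 9 planarises it. The step needs kinetic mono-addition without ketal scrambling (excess volatile 5, low temperature, amine quench once 11 is consumed) and cyclisation over oligomerisation or attack on the trisubstituted side-chain alkene (high dilution; that alkene could only close a ten-membered ring).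

Step 9
Reactants: 15 methyl 6-{(E)-5-[(tert-butyldimethylsilyl)oxy]-4-methylpent-3-en-1-yl}-2-methoxy-2,3,4,7-tetrahydrooxepine-2-carboxylate; 13 tert-butyl({1-[2,5-bis(tert-butyldimethylsilyloxy)phenyl]ethenyl}oxy)dimethylsilane
Product: 16 methyl (R)-2-{2-[2,5-bis(tert-butyldimethylsilyloxy)phenyl]-2-oxoethyl}-6-{(E)-5-[(tert-butyldimethylsilyl)oxy]-4-methylpent-3-en-1-yl}-2,3,4,7-tetrahydrooxepine-2-carboxylate
Conditions: 13 (1.5 equiv), confined chiral imidodiphosphorimidate Brønsted acid (IDPi, 3 mol%), toluene, −40 °C; Et3N quench
Reagents that add atoms: none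
Why: Proposed new method: the silylated chiral acid abstracts the methoxy group of 15 as its silyl ether, the planar seven-membered oxocarbenium ion (C2 bearing CO2Me) stays paired with the confined chiral anion, and enol silane 13 attacks the face left open by the anion, silyl transfer regenerating the catalyst and setting the (R)-quaternary centre (catalyst enantiomer to be chosen by screening); the closest known reaction types are IDPi-catalysed asymmetric Mukaiyama-type additions of enol silanes to cyclic aliphatic oxocarbenium ions from five- to seven-membered lactol acetates and Lewis-acid C-glycosylation of ulosonate ketal donors, the new element being a fully substituted, ester-bearing cationic carbon.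

Step 10
Reactants: 16 methyl (R)-2-{2-[2,5-bis(tert-butyldimethylsilyloxy)phenyl]-2-oxoethyl}-6-{(E)-5-[(tert-butyldimethylsilyl)oxy]-4-methylpent-3-en-1-yl}-2,3,4,7-tetrahydrooxepine-2-carboxylate
Product: 17 (R)-2-{2-[2,5-bis(tert-butyldimethylsilyloxy)phenyl]-2-oxoethyl}-6-{(E)-5-[(tert-butyldimethylsilyl)oxy]-4-methylpent-3-en-1-yl}-2,3,4,7-tetrahydrooxepine-2-carboxylic acid
Conditions: Me3SnOH (8 equiv), 1,2-dichloroethane, 80 °C; 0.5 N HCl wash
Reagents that add atoms: trimethyltin hydroxide, C[Sn](C)(C)O
Why: Trimethyltin hydroxide cleaves methyl esters by essentially neutral acyl substitution, which should spare the β-alkoxy ketone from retro-oxa-Michael ring opening and leave C2 untouched.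

Step 11
Reactants: 17 (R)-2-{2-[2,5-bis(tert-butyldimethylsilyloxy)phenyl]-2-oxoethyl}-6-{(E)-5-[(tert-butyldimethylsilyl)oxy]-4-methylpent-3-en-1-yl}-2,3,4,7-tetrahydrooxepine-2-carboxylic acid
Product: 18 (R)-2-[2-(2,5-dihydroxyphenyl)-2-oxoethyl]-6-[(E)-5-hydroxy-4-methylpent-3-en-1-yl]-2,3,4,7-tetrahydrooxepine-2-carboxylic acid
Conditions: Et3N·3HF (excess), THF/MeCN, 25 °C, argon
Reagents that add atoms: none
Why: Buffered fluoride desilylation removes the two aryl and the primary allylic silyl ethers under non-basic conditions, so that neither retro-oxa-Michael opening nor chromanone formation by the freed 2-hydroxyl should set in, and the inert atmosphere protects the hydroquinone.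

**Compound list**

1 | dimethyl oxalate | COC(=O)C(=O)OC | starting material
2 | but-3-en-1-ylmagnesium bromide | C=CCC[Mg]Br | starting material
3 | methyl 2-oxohex-5-enoate | C=CCCC(=O)C(=O)OC | intermediate
4 | methyl 2,2-dimethoxyhex-5-enoate | C=CCCC(OC)(OC)C(=O)OC | intermediate
5 | methyl 2-methoxyhexa-2,5-dienoate (mixture of C2=C3 isomers) | C=CCC=C(OC)C(=O)OC | intermediate
6 | 5-bromo-2-methylpent-2-ene | CC(C)=CCCBr | starting material
7 | (E)-5-bromo-2-methylpent-2-en-1-ol | C/C(=C\CCBr)CO | intermediate
8 | {[(E)-5-bromo-2-methylpent-2-en-1-yl]oxy}(tert-butyl)dimethylsilane | C/C(=C\CCBr)CO[Si](C)(C)C(C)(C)C | intermediate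
9 | 2-bromoprop-2-en-1-ol | C=C(Br)CO | starting material
10 | {(E)-5-[(tert-butyldimethylsilyl)oxy]-4-methylpent-3-en-1-yl}zinc bromide | C/C(=C\CC[Zn]Br)CO[Si](C)(C)C(C)(C)C | intermediate
11 | (E)-7-[(tert-butyldimethylsilyl)oxy]-6-methyl-2-methylidenehept-5-en-1-ol | C/C(=C\CCC(=C)CO)CO[Si](C)(C)C(C)(C)C | intermediate
12 | 1-(2,5-dihydroxyphenyl)ethan-1-one | CC(=O)c1cc(O)ccc1O | starting material
13 | tert-butyl({1-[2,5-bis(tert-butyldimethylsilyloxy)phenyl]ethenyl}oxy)dimethylsilane | C=C(O[Si](C)(C)C(C)(C)C)c1cc(O[Si](C)(C)C(C)(C)C)ccc1O[Si](C)(C)C(C)(C)C | intermediate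
14 | methyl 2-({(E)-7-[(tert-butyldimethylsilyl)oxy]-6-methyl-2-methylidenehept-5-en-1-yl}oxy)-2-methoxyhex-5-enoate (racemic) | C=CCCC(OC)(OCC(=C)CC/C=C(\C)CO[Si](C)(C)C(C)(C)C)C(=O)OC | intermediate
15 | methyl 6-{(E)-5-[(tert-butyldimethylsilyl)oxy]-4-methylpent-3-en-1-yl}-2-methoxy-2,3,4,7-tetrahydrooxepine-2-carboxylate (racemic) | COC(=O)C1(OC)CCC=C(CC/C=C(\C)CO[Si](C)(C)C(C)(C)C)CO1 | intermediate
16 | methyl (R)-2-{2-[2,5-bis(tert-butyldimethylsilyloxy)phenyl]-2-oxoethyl}-6-{(E)-5-[(tert-butyldimethylsilyl)oxy]-4-methylpent-3-en-1-yl}-2,3,4,7-tetrahydrooxepine-2-carboxylate | C/C(=C\CCC1=CCC[C@@](CC(=O)c2cc(O[Si](C)(C)C(C)(C)C)ccc2O[Si](C)(C)C(C)(C)C)(C(=O)OC)OC1)CO[Si](C)(C)C(C)(C)C | intermediate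
17 | (R)-2-{2-[2,5-bis(tert-butyldimethylsilyloxy)phenyl]-2-oxoethyl}-6-{(E)-5-[(tert-butyldimethylsilyl)oxy]-4-methylpent-3-en-1-yl}-2,3,4,7-tetrahydrooxepine-2-carboxylic acid | C/C(=C\CCC1=CCC[C@@](CC(=O)c2cc(O[Si](C)(C)C(C)(C)C)ccc2O[Si](C)(C)C(C)(C)C)(C(=O)O)OC1)CO[Si](C)(C)C(C)(C)C | intermediate
18 | (R)-2-[2-(2,5-dihydroxyphenyl)-2-oxoethyl]-6-[(E)-5-hydroxy-4-methylpent-3-en-1-yl]-2,3,4,7-tetrahydrooxepine-2-carboxylic acid | C/C(=C\CCC1=CCC[C@@](CC(=O)c2cc(O)ccc2O)(C(=O)O)OC1)CO | target

**Step count and risks**

Total step count: 11. Longest linear sequence: 7 steps (steps 4, 5, 6, 8, 9, 10, 11; the branch through steps 1, 2, 3, 8, 9, 10, 11 is equally long).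

Steps most likely to fail:

1. Step 9. What may go wrong is insufficient facial discrimination at the planar, ester-bearing oxocarbenium ion, or diversion of the cation by loss of the C3 proton (cyclic enol ether) or by endocyclic C–O cleavage. The fallback uses known chemistry, sets out from 3, 13 and 11, and returns at 16; here the oxygen on C2 comes from the keto group and the ether is closed at the allylic carbon.
   - Mukaiyama aldol addition of 13 to the chelating α-keto ester 3, catalysed by Cu(OTf)2 with a tert-butyl-bis(oxazoline) ligand (10 mol%, ligand enantiomer chosen for the R adduct; THF, −78 °C; 1 N HCl work-up), should give the tertiary alcohol methyl (R)-2-{2-[2,5-bis(tert-butyldimethylsilyloxy)phenyl]-2-oxoethyl}-2-hydroxyhex-5-enoate F1.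
   - Alcohol 11 is converted with CBr4 and PPh3 into the allylic bromide {[(E)-6-(bromomethyl)-2-methylhepta-2,6-dien-1-yl]oxy}(tert-butyl)dimethylsilane F2.
   - Silver-assisted O-alkylation of F1 with F2 (AgOTf, 2,6-di-tert-butyl-4-methylpyridine, CH2Cl2), which avoids the basic conditions that would trigger retro-aldol cleavage, should give the ether methyl (R)-2-{2-[2,5-bis(tert-butyldimethylsilyloxy)phenyl]-2-oxoethyl}-2-({(E)-7-[(tert-butyldimethylsilyl)oxy]-6-methyl-2-methylidenehept-5-en-1-yl}oxy)hex-5-enoate F3.
   - Ring-closing metathesis of F3 with the second-generation Hoveyda–Grubbs catalyst closes the oxepene to 16.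

2. Step 8. What may go wrong is acid-mediated scrambling of the mixed ketal into symmetrical ketals before ring closure, or sluggish protonation of the deactivated enol ether. The fallback sets out from 4 and 11 and returns at 15.
   - Ketal 4 is converted with acetyl chloride (cat. ZnCl2) into the α-chloro ether methyl 2-chloro-2-methoxyhex-5-enoate F4.
   - Substitution of F4 with 11 promoted by AgOTf and 2,6-di-tert-butyl-4-methylpyridine should give 14 irreversibly and in the absence of acid.
   - 14 is isolated and cyclised in a separate operation under the metathesis conditions of step 8 to give 15.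

3. Step 10. What may go wrong is slow acyl substitution at the hindered ester, with retro-oxa-Michael ring opening (and loss of configuration at C2) taking over on prolonged heating. The fallback sets out from 16 and returns at 17.
   - Nucleophilic demethylation with anhydrous LiI in refluxing ethyl acetate attacks the unhindered O-methyl carbon (alkyl–oxygen instead of acyl–oxygen cleavage), and acidification gives 17.
   - No compound outside the list arises (none F0).

**Further compounds**

F1 | step 9 | methyl (R)-2-{2-[2,5-bis(tert-butyldimethylsilyloxy)phenyl]-2-oxoethyl}-2-hydroxyhex-5-enoate | C=CCC[C@@](CC(=O)c1cc(O[Si](C)(C)C(C)(C)C)ccc1O[Si](C)(C)C(C)(C)C)(C(=O)OC)O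
F2 | step 9 | {[(E)-6-(bromomethyl)-2-methylhepta-2,6-dien-1-yl]oxy}(tert-butyl)dimethylsilane | C/C(=C\CCC(=C)CBr)CO[Si](C)(C)C(C)(C)C
F3 | step 9 | methyl (R)-2-{2-[2,5-bis(tert-butyldimethylsilyloxy)phenyl]-2-oxoethyl}-2-({(E)-7-[(tert-butyldimethylsilyl)oxy]-6-methyl-2-methylidenehept-5-en-1-yl}oxy)hex-5-enoate | C=CCC[C@@](CC(=O)c1cc(O[Si](C)(C)C(C)(C)C)ccc1O[Si](C)(C)C(C)(C)C)(C(=O)OC)OCC(=C)CC/C=C(\C)CO[Si](C)(C)C(C)(C)C
F4 | step 8 | methyl 2-chloro-2-methoxyhex-5-enoate (racemic) | C=CCCC(Cl)(OC)C(=O)OC
F0 | step 10 | none | none
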